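The route cuts ring B, the acetyl-bearing ring (B1 acetyl carbon, B2/B4/B6 oxygenated, B3 methyl, B5 bridge carbon), into a four-carbon and a two-carbon piece. One thermal operation joins a cyclobutenone (supplying B4, B1, B6, B5) with an oxygenated propyne (B3 plus methyl, B2 plus oxygen): B3–B4 and B1–B2 form, B4–B5 re-forms, and the alternating oxygen pattern of a hexasubstituted benzene emerges with B1 left free for late acetylation. The precursor is a racemic 3-benzyloxycyclobutenone whose saturated carbon already carries the CH2 bridge and the fully substituted, benzyl-protected ring A (butanoyl, methyl, methoxy).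

Key step: step 10

Atom labels: ring B is the acetyl ring (B1 C–acetyl, B2 C–OH, B3 C–CH3, B4 C–OH, B5 bridge carbon, B6 C–OH); ring A is the butanoyl ring, and its positions are named in words by their substituents.

Remark on the chemistry: benzyl 1-alkynyl ethers are prone to [3,3]-sigmatropic rearrangement on gentle warming, well below the temperature at which a cyclobutenone opens. The propyne partner of the key step therefore carries a triisopropylsilyl group on oxygen, and benzyl ethynyl ether is used only in the cold [2+2] step that makes the cyclobutenone.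

Step 1
Reactants: 1 2,4,6-trihydroxytoluene; 2 butanoyl chloride
Product: 3 1-(2,4,6-trihydroxy-3-methylphenyl)butan-1-one
Conditions: AlCl3 (3 equiv), PhNO2, 0 → 50 °C; then ice/aq HCl
Reagents that add atoms: none
Why: Friedel–Crafts acylation of the electron-rich phloroglucinol ring should give a single C-acyl product, because the two unsubstituted ring carbons of 1 are equivalent and the first acyl group deactivates the ring towards a second one.

Step 2
Reactants: 3 1-(2,4,6-trihydroxy-3-methylphenyl)butan-1-one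
Product: 4 1-(2,6-dihydroxy-4-methoxy-3-methylphenyl)butan-1-one (aspidinol)
Conditions: Me2SO4 (1.0 equiv), K2CO3 (1.0 equiv), acetone, rt
Reagents that add atoms: dimethyl sulfate, COS(=O)(=O)OC
Why: Williamson O-methylation with one equivalent of base and electrophile should go to the hydroxyl para to the ketone, which is the most acidic one and takes no part in the hydrogen-bonded chelate that shields the two ortho hydroxyls.

Step 3
Reactants: 4 1-(2,6-dihydroxy-4-methoxy-3-methylphenyl)butan-1-one
Product: 6 3-butanoyl-2,4-dihydroxy-6-methoxy-5-methylbenzaldehyde, via aryl iminium chloride 5 (not isolated)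
Conditions: POCl3 (1.5 equiv), DMF (3 equiv), EtOAc, 0 °C → rt; then H2O, 60 °C
Reagents that add atoms: N,N-dimethylformamide, CN(C)C=O; water, O
Why: Vilsmeier–Haack formylation should attack the only unsubstituted carbon of ring A, which lies between the methoxy group and a hydroxyl group and is activated by three oxygen substituents, so that in the cold it reacts before the enolisable ketone can, and aqueous hydrolysis of the iminium salt 5 releases the aldehyde.

Step 4
Reactants: 6 3-butanoyl-2,4-dihydroxy-6-methoxy-5-methylbenzaldehyde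
Product: 7 2,4-bis(benzyloxy)-3-butanoyl-6-methoxy-5-methylbenzaldehyde
Conditions: BnBr (2.5 equiv), K2CO3 (3 equiv), Bu4NI (cat.), DMF, 60 °C
Reagents that add atoms: benzyl bromide, BrCc1ccccc1
Why: Williamson benzylation in a dipolar aprotic solvent should etherify both chelated phenols, and with every ring carbon already substituted no C-benzylation at a ring CH can interfere.

Step 5
Reactants: 7 2,4-bis(benzyloxy)-3-butanoyl-6-methoxy-5-methylbenzaldehyde
Product: 10 3-[2,4-bis(benzyloxy)-3-butanoyl-6-methoxy-5-methylphenyl]propanoic acid, via arylidene Meldrum's acid 8 (not isolated), via benzylic Meldrum's acid 9 (not isolated)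
Conditions: Meldrum's acid (1.2 equiv), HCO2H–NEt3 (5:2), rt → 100 °C
Reagents that add atoms: Meldrum's acid (2,2-dimethyl-1,3-dioxane-4,6-dione), CC1(C)OC(=O)CC(=O)O1; water (released in the condensation, taken up again in the ring opening), O
Why: Knoevenagel condensation with Meldrum's acid, conjugate hydride transfer from formate to the alkylidene 8 and ring opening with decarboxylation of 9 should run in one pot (reductive Knoevenagel homologation), and this metal-free reduction spares the benzyl ethers and the hindered aryl ketone.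

Step 6
Reactants: 11 benzyl alcohol; 12 trichloroethene
Product: 13 benzyl (E)-1,2-dichloroethenyl ether
Conditions: KH (1.2 equiv), THF, 0 °C; then 12 (1.1 equiv), 0 °C → rt
Reagents that add atoms: none
Why: Potassium benzyloxide should convert trichloroethene into the trans-dichloro enol ether by base-induced loss of HCl and anti addition of the alkoxide to the transient dichloroethyne (net nucleophilic vinylic substitution), which gives a stable store for the ynol ether.

Step 7
Reactants: 13 benzyl (E)-1,2-dichloroethenyl ether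
Product: 15 benzyl ethynyl ether, via lithium alkoxyacetylide 14 (not isolated)
Conditions: n-BuLi (2.3 equiv), THF, –78 °C; then sat. aq NH4Cl, –78 → 0 °C; kept below 20 °C and used the same day
Reagents that add atoms: none
Why: Dehydrochlorination and chlorine–lithium exchange by n-BuLi should give the lithium alkoxyacetylide 14 (the standard passage from dichlorovinyl ethers to ynol ethers), and cold protonation delivers the terminal ynol ether without exposing it to heat.

Step 8
Reactants: 10 3-[2,4-bis(benzyloxy)-3-butanoyl-6-methoxy-5-methylphenyl]propanoic acid; 15 benzyl ethynyl ether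
Product: 18 3-(benzyloxy)-4-{[2,4-bis(benzyloxy)-3-butanoyl-6-methoxy-5-methylphenyl]methyl}cyclobut-2-en-1-one (racemic), via acid chloride 16 (not isolated), via arylmethylketene 17 (not isolated)
Conditions: (COCl)2 (1.5 equiv), DMF (cat.), CH2Cl2, 0 °C → rt, evaporate; then 15 (2.5 equiv), NEt3 (1.3 equiv, slow addition), CH2Cl2, 0 °C → rt
Reagents that add atoms: none
Why: Dehydrochlorination of the acid chloride 16 by NEt3 gives the aldoketene 17, which the excess ynol ether should trap in a [2+2] cycloaddition (ketene–alkoxyalkyne route to 3-alkoxycyclobutenones) with the nucleophilic CH terminus of 15 bonding to the ketene carbonyl carbon, so that the benzyloxy group sits on ring carbon 3 and the benzylic arm on ring carbon 4; the stereocentre at ring carbon 4 forms without control (racemate) and is erased in step 10.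

Step 9
Reactants: 19 propyne
Product: 22 triisopropyl(prop-1-yn-1-yloxy)silane, via prop-1-ynyllithium 20 (not isolated), via lithium prop-1-ynolate 21 (not isolated)
Conditions: n-BuLi (1.0 equiv), THF, –78 °C; t-BuOOLi [from t-BuOOH and LiN(SiMe3)2], THF, –78 → 0 °C; then i-Pr3SiOTf, –78 °C → rt
Reagents that add atoms: tert-butyl hydroperoxide, CC(C)(C)OO; triisopropylsilyl trifluoromethanesulfonate, CC(C)[Si](C(C)C)(C(C)C)OS(=O)(=O)C(F)(F)F
Why: Oxidation of the lithium acetylide 20 with lithium tert-butyl peroxide should give the ynolate 21 (electrophilic oxygen transfer to a carbanion), and the bulky silyl triflate silylates the ynolate on oxygen to give a thermally robust silyl ynol ether.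

Step 10
Reactants: 18 3-(benzyloxy)-4-{[2,4-bis(benzyloxy)-3-butanoyl-6-methoxy-5-methylphenyl]methyl}cyclobut-2-en-1-one; 22 triisopropyl(prop-1-yn-1-yloxy)silane
Product: 27 1-[2,6-bis(benzyloxy)-3-{[6-(benzyloxy)-2-hydroxy-3-methyl-4-(triisopropylsilyloxy)phenyl]methyl}-4-methoxy-5-methylphenyl]butan-1-one, via vinylketene 23 (not isolated), via vinylcyclobutenone 24 (not isolated), via dienylketene 25 (not isolated), via cyclohexadienone 26 (not isolated)
Conditions: 22 (2 equiv), toluene (0.1 M), argon, 80 °C then 110 °C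
Reagents that add atoms: none
Why: On heating, 18 should undergo conrotatory four-electron ring opening to the vinylketene 23, whose ketene C=C bond takes up the silyl ynol ether 22 in a [2+2] cycloaddition to give the 4-vinylcyclobutenone 24; a second four-electron opening then gives the dienylketene 25, which cyclises to the cyclohexadienone 26 and enolises to the phenol 27. This is the Danheiser benzannulation in its siloxyalkyne form, applied here to a 3-alkoxycyclobutenone. Ring B, the only ring formed, is closed by a thermal disrotatory six-electron electrocyclisation that restores the B4–B5 bond after the cycloaddition has made B3–B4 and B1–B2. No stereocentre is created, and the racemic sp3 carbon of 18 ends as the aromatic carbon B5. The step needs regiocontrol in the cycloaddition and outward rotation in the first ring opening: the electron-rich, methyl-bearing β-carbon of the ynol ether attacks the central ketene carbon, so the methyl group lands at B3 between the new phenol at B4 and the silyl ether at B2, and the benzylic arm, like other alkyl groups on the sp3 carbon, should turn outward, away from the ketene, which prevents a 1,5-hydrogen shift and places it on the outside for the final closure. The conditions are neutral, so the butanoyl ketone and the benzyl ethers of ring A should pass unchanged, and the excess of alkyne is meant to intercept the vinylketene before it dimerises or acylates the product phenol.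

Step 11
Reactants: 27 1-[2,6-bis(benzyloxy)-3-{[6-(benzyloxy)-2-hydroxy-3-methyl-4-(triisopropylsilyloxy)phenyl]methyl}-4-methoxy-5-methylphenyl]butan-1-one
Product: 28 1-[2,6-bis(benzyloxy)-3-{[6-(benzyloxy)-2,4-dihydroxy-3-methylphenyl]methyl}-4-methoxy-5-methylphenyl]butan-1-one
Conditions: Bu4NF (1.2 equiv), AcOH (1.2 equiv), THF, 0 °C
Reagents that add atoms: none
Why: Fluoride-induced desilylation should cleave the aryl silyl ether selectively, the acetic acid buffer keeping the electron-rich resorcinol out of its oxidisable phenoxide form while the benzyl ethers and the ketone are inert.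

Step 12
Reactants: 28 1-[2,6-bis(benzyloxy)-3-{[6-(benzyloxy)-2,4-dihydroxy-3-methylphenyl]methyl}-4-methoxy-5-methylphenyl]butan-1-one
Product: 29 1-[3-{[3-acetyl-2-(benzyloxy)-4,6-dihydroxy-5-methylphenyl]methyl}-2,6-bis(benzyloxy)-4-methoxy-5-methylphenyl]butan-1-one
Conditions: Ac2O (1.2 equiv), BF3·OEt2 (3 equiv), CH2Cl2, 0 °C → rt; then aq NaOAc
Reagents that add atoms: acetic anhydride, CC(=O)OC(C)=O
Why: Friedel–Crafts C-acetylation (with Fries-type transfer of any O-acetyl group under the same Lewis acid) should occur at B1, the only unsubstituted carbon of either ring, which lies ortho to the B2 hydroxyl and para to the B4 hydroxyl and gives a hydrogen-bonded ortho-hydroxy ketone.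

Step 13
Reactants: 29 1-[3-{[3-acetyl-2-(benzyloxy)-4,6-dihydroxy-5-methylphenyl]methyl}-2,6-bis(benzyloxy)-4-methoxy-5-methylphenyl]butan-1-one
Product: 30 1-{3-[(3-acetyl-2,4,6-trihydroxy-5-methylphenyl)methyl]-2,6-dihydroxy-4-methoxy-5-methylphenyl}butan-1-one (CNP0258463.0)
Conditions: H2 (1 atm), Pd/C (10%), EtOAc–MeOH, rt
Reagents that add atoms: none
Why: Catalytic hydrogenolysis should cleave the three benzyl aryl ethers under neutral conditions while the methyl ether, the diarylmethane bridge and the two chelated aryl ketones stay intact, so that all phenols are freed in one operation.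

Compound list
1 | 2,4,6-trihydroxytoluene | Cc1c(O)cc(O)cc1O | starting material
2 | butanoyl chloride | CCCC(Cl)=O | starting material
3 | 1-(2,4,6-trihydroxy-3-methylphenyl)butan-1-one | CCCC(=O)c1c(O)c(C)c(O)cc1O | intermediate
4 | 1-(2,6-dihydroxy-4-methoxy-3-methylphenyl)butan-1-one (aspidinol) | CCCC(=O)c1c(O)c(C)c(OC)cc1O | intermediate
5 | [(3-butanoyl-2,4-dihydroxy-6-methoxy-5-methylphenyl)methylidene]dimethylammonium chloride | CCCC(=O)c1c(O)c(C)c(OC)c(C=[N+](C)C)c1O.[Cl-] | intermediate
6 | 3-butanoyl-2,4-dihydroxy-6-methoxy-5-methylbenzaldehyde | CCCC(=O)c1c(O)c(C)c(OC)c(C=O)c1O | intermediate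
7 | 2,4-bis(benzyloxy)-3-butanoyl-6-methoxy-5-methylbenzaldehyde | CCCC(=O)c1c(OCc2ccccc2)c(C)c(OC)c(C=O)c1OCc1ccccc1 | intermediate
8 | 5-{[2,4-bis(benzyloxy)-3-butanoyl-6-methoxy-5-methylphenyl]methylidene}-2,2-dimethyl-1,3-dioxane-4,6-dione | CCCC(=O)c1c(OCc2ccccc2)c(C)c(OC)c(C=C2C(=O)OC(C)(C)OC2=O)c1OCc1ccccc1 | intermediate
9 | 5-{[2,4-bis(benzyloxy)-3-butanoyl-6-methoxy-5-methylphenyl]methyl}-2,2-dimethyl-1,3-dioxane-4,6-dione | CCCC(=O)c1c(OCc2ccccc2)c(C)c(OC)c(CC2C(=O)OC(C)(C)OC2=O)c1OCc1ccccc1 | intermediate
10 | 3-[2,4-bis(benzyloxy)-3-butanoyl-6-methoxy-5-methylphenyl]propanoic acid | CCCC(=O)c1c(OCc2ccccc2)c(C)c(OC)c(CCC(=O)O)c1OCc1ccccc1 | intermediate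
11 | benzyl alcohol | OCc1ccccc1 | starting material
12 | trichloroethene | ClC=C(Cl)Cl | starting material
13 | benzyl (E)-1,2-dichloroethenyl ether | Cl/C=C(/Cl)OCc1ccccc1 | intermediate
14 | lithium 2-(benzyloxy)ethynide | [Li]C#COCc1ccccc1 | intermediate
15 | benzyl ethynyl ether | C#COCc1ccccc1 | intermediate
16 | 3-[2,4-bis(benzyloxy)-3-butanoyl-6-methoxy-5-methylphenyl]propanoyl chloride | CCCC(=O)c1c(OCc2ccccc2)c(C)c(OC)c(CCC(Cl)=O)c1OCc1ccccc1 | intermediate
17 | 3-[2,4-bis(benzyloxy)-3-butanoyl-6-methoxy-5-methylphenyl]prop-1-en-1-one (the ketene) | CCCC(=O)c1c(OCc2ccccc2)c(C)c(OC)c(CC=C=O)c1OCc1ccccc1 | intermediate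
18 | 3-(benzyloxy)-4-{[2,4-bis(benzyloxy)-3-butanoyl-6-methoxy-5-methylphenyl]methyl}cyclobut-2-en-1-one (racemic) | CCCC(=O)c1c(OCc2ccccc2)c(C)c(OC)c(CC2C(=O)C=C2OCc2ccccc2)c1OCc1ccccc1 | intermediate
19 | propyne | CC#C | starting material
20 | prop-1-yn-1-yllithium | [Li]C#CC | intermediate
21 | lithium prop-1-yn-1-olate | [Li+].CC#C[O-] | intermediate
22 | triisopropyl(prop-1-yn-1-yloxy)silane | CC#CO[Si](C(C)C)(C(C)C)C(C)C | intermediate
23 | (3Z)-3-(benzyloxy)-5-[2,4-bis(benzyloxy)-3-butanoyl-6-methoxy-5-methylphenyl]penta-1,3-dien-1-one | CCCC(=O)c1c(OCc2ccccc2)c(C)c(OC)c(C/C=C(OCc2ccccc2)/C=C=O)c1OCc1ccccc1 | intermediate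
24 | 4-{(1Z)-1-(benzyloxy)-3-[2,4-bis(benzyloxy)-3-butanoyl-6-methoxy-5-methylphenyl]prop-1-en-1-yl}-2-methyl-3-(triisopropylsilyloxy)cyclobut-2-en-1-one (racemic) | CCCC(=O)c1c(OCc2ccccc2)c(C)c(OC)c(C/C=C(OCc2ccccc2)/C2C(=O)C(C)=C2O[Si](C(C)C)(C(C)C)C(C)C)c1OCc1ccccc1 | intermediate
25 | (3E,5Z)-5-(benzyloxy)-7-[2,4-bis(benzyloxy)-3-butanoyl-6-methoxy-5-methylphenyl]-2-methyl-3-(triisopropylsilyloxy)hepta-1,3,5-trien-1-one | CCCC(=O)c1c(OCc2ccccc2)c(C)c(OC)c(C/C=C(OCc2ccccc2)/C=C(O[Si](C(C)C)(C(C)C)C(C)C)\C(C)=C=O)c1OCc1ccccc1 | intermediate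
26 | 5-(benzyloxy)-6-{[2,4-bis(benzyloxy)-3-butanoyl-6-methoxy-5-methylphenyl]methyl}-2-methyl-3-(triisopropylsilyloxy)cyclohexa-2,4-dien-1-one (racemic) | CCCC(=O)c1c(OCc2ccccc2)c(C)c(OC)c(CC2C(=O)C(C)=C(O[Si](C(C)C)(C(C)C)C(C)C)C=C2OCc2ccccc2)c1OCc1ccccc1 | intermediate
27 | 1-[2,6-bis(benzyloxy)-3-{[6-(benzyloxy)-2-hydroxy-3-methyl-4-(triisopropylsilyloxy)phenyl]methyl}-4-methoxy-5-methylphenyl]butan-1-one | CCCC(=O)c1c(OCc2ccccc2)c(C)c(OC)c(Cc2c(O)c(C)c(O[Si](C(C)C)(C(C)C)C(C)C)cc2OCc2ccccc2)c1OCc1ccccc1 | intermediate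
28 | 1-[2,6-bis(benzyloxy)-3-{[6-(benzyloxy)-2,4-dihydroxy-3-methylphenyl]methyl}-4-methoxy-5-methylphenyl]butan-1-one | CCCC(=O)c1c(OCc2ccccc2)c(C)c(OC)c(Cc2c(O)c(C)c(O)cc2OCc2ccccc2)c1OCc1ccccc1 | intermediate
29 | 1-[3-{[3-acetyl-2-(benzyloxy)-4,6-dihydroxy-5-methylphenyl]methyl}-2,6-bis(benzyloxy)-4-methoxy-5-methylphenyl]butan-1-one | CCCC(=O)c1c(OCc2ccccc2)c(C)c(OC)c(Cc2c(O)c(C)c(O)c(C(C)=O)c2OCc2ccccc2)c1OCc1ccccc1 | intermediate
30 | 1-{3-[(3-acetyl-2,4,6-trihydroxy-5-methylphenyl)methyl]-2,6-dihydroxy-4-methoxy-5-methylphenyl}butan-1-one (CNP0258463.0; no stereocentre) | CCCC(=O)c1c(O)c(C)c(OC)c(Cc2c(O)c(C)c(O)c(C(C)=O)c2O)c1O | target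

Total step count: 13 steps.
Longest linear sequence: 10 steps (steps 1, 2, 3, 4, 5, 8, 10, 11, 12, 13). Steps 6–7 (benzyl ethynyl ether) and step 9 (silyl ynol ether) are side branches.

Steps most likely to fail

1. Step 10 (key step). The donor-substituted cyclobutenone may open sluggishly. The vinylketene, once formed, may dimerise, may undergo a 1,5-hydrogen shift from the benzylic CH2 if the arm rotates inward, or may acylate the product phenol before the alkyne captures it. The fallback gives up the benzannulation and joins two finished monomers; it sets out from 4 and comes back to the route at 30. Aminomethylation of 4 at its one unsubstituted ring carbon with dimethyl(methylidene)ammonium iodide in MeCN (Mannich reaction) should give the Mannich base 1-{3-[(dimethylamino)methyl]-2,6-dihydroxy-4-methoxy-5-methylphenyl}butan-1-one F1. Separately, C-acetylation of 1 (Ac2O, BF3·OEt2) should give 1-(2,4,6-trihydroxy-3-methylphenyl)ethan-1-one F2. Heating F1 with F2 in dioxane should expel dimethylamine and generate the ortho-quinone methide 2-butanoyl-3-hydroxy-5-methoxy-4-methyl-6-methylidenecyclohexa-2,4-dien-1-one F3. F2 should capture F3 at its only free ring carbon and give 30 directly, the usual way to unsymmetrical methylene-bridged acylphloroglucinols.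

2. Step 8. Self-condensation of the monosubstituted ketene may outrun its capture, and the heat-sensitive ynol ether may decay in the presence of the amine. The fallback replaces the aldoketene by a chloroketene, which is more electrophilic and cycloadds faster than it dimerises; it sets out from 7 and comes back at 18. Condensation of 7 with Meldrum's acid in the presence of Hantzsch ester (L-proline cat., EtOH, rt) should stop at 9, which is then isolated. Chlorination of 9 at its acidic carbon with N-chlorosuccinimide should give 5-{[2,4-bis(benzyloxy)-3-butanoyl-6-methoxy-5-methylphenyl]methyl}-5-chloro-2,2-dimethyl-1,3-dioxane-4,6-dione F4. Ring opening and decarboxylation in aqueous acetic acid at 100 °C should give 3-[2,4-bis(benzyloxy)-3-butanoyl-6-methoxy-5-methylphenyl]-2-chloropropanoic acid F5 (racemic). Oxalyl chloride should convert it into 3-[2,4-bis(benzyloxy)-3-butanoyl-6-methoxy-5-methylphenyl]-2-chloropropanoyl chloride F6. NEt3 in the presence of 15 should give the chloroketene 3-[2,4-bis(benzyloxy)-3-butanoyl-6-methoxy-5-methylphenyl]-2-chloroprop-1-en-1-one F7 and, by [2+2] cycloaddition with the same regiochemistry, 3-(benzyloxy)-4-{[2,4-bis(benzyloxy)-3-butanoyl-6-methoxy-5-methylphenyl]methyl}-4-chlorocyclobut-2-en-1-one F8 (racemic). Reductive dechlorination with Zn in AcOH–TMEDA–EtOH, the standard treatment of 4-chlorocyclobutenones, should return 18.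

3. Step 12. The Lewis acid may remove or shift benzyl groups and may cleave the electron-rich diarylmethane bridge before C-acylation is complete, or acetylation may stop on oxygen. The fallback brings in the acetyl group by cross-coupling under non-acidic conditions; it sets out from 28 and comes back at 29. Iodination of 28 at B1 with N-iodosuccinimide (MeCN, 0 °C) should give 1-[2,6-bis(benzyloxy)-3-{[2-(benzyloxy)-4,6-dihydroxy-3-iodo-5-methylphenyl]methyl}-4-methoxy-5-methylphenyl]butan-1-one F9. Stille coupling with tributyl(1-ethoxyvinyl)stannane (PdCl2(PPh3)2 cat., dioxane, 90 °C) should give the enol ether 1-[2,6-bis(benzyloxy)-3-{[2-(benzyloxy)-3-(1-ethoxyethenyl)-4,6-dihydroxy-5-methylphenyl]methyl}-4-methoxy-5-methylphenyl]butan-1-one F10. Brief treatment with 1 M HCl in THF at rt should hydrolyse the enol ether to the methyl ketone 29.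

Further compounds
F1 | step 10 | 1-{3-[(dimethylamino)methyl]-2,6-dihydroxy-4-methoxy-5-methylphenyl}butan-1-one | CCCC(=O)c1c(O)c(C)c(OC)c(CN(C)C)c1O
F2 | step 10 | 1-(2,4,6-trihydroxy-3-methylphenyl)ethan-1-one | CC(=O)c1c(O)cc(O)c(C)c1O
F3 | step 10 | 2-butanoyl-3-hydroxy-5-methoxy-4-methyl-6-methylidenecyclohexa-2,4-dien-1-one | CCCC(=O)C1=C(O)C(C)=C(OC)C(=C)C1=O
F4 | step 8 | 5-{[2,4-bis(benzyloxy)-3-butanoyl-6-methoxy-5-methylphenyl]methyl}-5-chloro-2,2-dimethyl-1,3-dioxane-4,6-dione | CCCC(=O)c1c(OCc2ccccc2)c(C)c(OC)c(CC2(Cl)C(=O)OC(C)(C)OC2=O)c1OCc1ccccc1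
F5 | step 8 | 3-[2,4-bis(benzyloxy)-3-butanoyl-6-methoxy-5-methylphenyl]-2-chloropropanoic acid (racemic) | CCCC(=O)c1c(OCc2ccccc2)c(C)c(OC)c(CC(Cl)C(=O)O)c1OCc1ccccc1
F6 | step 8 | 3-[2,4-bis(benzyloxy)-3-butanoyl-6-methoxy-5-methylphenyl]-2-chloropropanoyl chloride (racemic) | CCCC(=O)c1c(OCc2ccccc2)c(C)c(OC)c(CC(Cl)C(Cl)=O)c1OCc1ccccc1
F7 | step 8 | 3-[2,4-bis(benzyloxy)-3-butanoyl-6-methoxy-5-methylphenyl]-2-chloroprop-1-en-1-one | CCCC(=O)c1c(OCc2ccccc2)c(C)c(OC)c(CC(Cl)=C=O)c1OCc1ccccc1
F8 | step 8 | 3-(benzyloxy)-4-{[2,4-bis(benzyloxy)-3-butanoyl-6-methoxy-5-methylphenyl]methyl}-4-chlorocyclobut-2-en-1-one (racemic) | CCCC(=O)c1c(OCc2ccccc2)c(C)c(OC)c(CC2(Cl)C(=O)C=C2OCc2ccccc2)c1OCc1ccccc1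
F9 | step 12 | 1-[2,6-bis(benzyloxy)-3-{[2-(benzyloxy)-4,6-dihydroxy-3-iodo-5-methylphenyl]methyl}-4-methoxy-5-methylphenyl]butan-1-one | CCCC(=O)c1c(OCc2ccccc2)c(C)c(OC)c(Cc2c(O)c(C)c(O)c(I)c2OCc2ccccc2)c1OCc1ccccc1
F10 | step 12 | 1-[2,6-bis(benzyloxy)-3-{[2-(benzyloxy)-3-(1-ethoxyethenyl)-4,6-dihydroxy-5-methylphenyl]methyl}-4-methoxy-5-methylphenyl]butan-1-one | CCCC(=O)c1c(OCc2ccccc2)c(C)c(OC)c(Cc2c(O)c(C)c(O)c(C(=C)OCC)c2OCc2ccccc2)c1OCc1ccccc1
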